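Assumption: the SMILES carries no descriptor for the C5–C1' biaryl axis, so the racemic mixture of the two atropisomers is taken as the target.

## Analysis of the target

The target is a fully aromatic 5,1'-linked naphthylisoquinoline. Its isoquinoline consists of ring A (N2, C1, C3, C4, C4a, C8a; methyl groups on C1 and C3) and ring B (C4a, C5, C6, C7, C8, C8a; methoxy groups on C6 and C8). C5 is bonded to C1' of a naphthalene made of ring C (C1', C2', C3', C4', C4a', C8a'; methyl on C2', methoxy on C4') and ring D (C5' to C8'; methoxy on C5'). There is no sp3 stereocentre; the only stereogenic element is the C5–C1' axis, flanked by C6–OMe and C4a (peri H on C4) on one side and by C2'–CH3 and C8a' (peri H on C8') on the other, so rotation is blocked. Sensitive sites are the basic nitrogen, the acidic C1 methyl group (an aza-benzylic position that strong bases deprotonate) and three electron-rich rings (B, C, D) that are easily oxidised and offer electrophiles more than one site (C5 against C7, C1' against C8'). The hard part is the C5–C1' bond: a tetra-ortho-substituted biaryl bond between two electron-rich partners, where the metal-centred bond formation of a cross-coupling is at its slowest. A second cost lies in the naphthalene half, because a 1-functionalised 4,5-dimethoxy-2-methylnaphthalene is not commercial and normally needs a ring synthesis of its own. The feature the route exploits is the para relationship, inside ring C, of the axis carbon C1' and the oxygen-bearing C4'. The unit C1'–C2'(CH3)=C3'–C4'(O) is that of a 1,4-naphthoquinone monoketal with C1' as carbonyl carbon and C4' as ketal carbon, so C5–C1' can be made by carbonyl addition while ring C is not yet aromatic. A supporting feature is N2 between the methyl-bearing C1 and C3 of ring A, the imprint of a 1,3-dimethyl-2-benzopyrylium ion whose ring oxygen is exchanged for nitrogen.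

## Retrosynthetic reasoning

**12 to 11.** The first cut removes the aromaticity of ring C, not a bond between the halves. Target 12 is traced back to carbinol 11, in which C1' is sp3 (hydroxyl plus the isoquinolinyl group) and C4' is a dimethyl ketal. The forward reaction is a two-electron reductive aromatisation that expels the C1' hydroxyl group and one C4' methoxy group. The remaining methoxy group is the one the target needs, so no late O-methylation next to a free nitrogen is required. The gain is that the crowded axis is never made by forcing two planar arenes together; it appears when a carbinol collapses to an arene, driven by aromatisation.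

**11 to 9 and 5.** The C5–C1' bond is cut as a carbonyl addition. C5 is the nucleophile (aryl-magnesium species 10, made in the flask from iodide 9) and C1' the electrophile (carbonyl carbon of quinone monoketal 5). C1' is the only carbon of ring C that can be a carbonyl carbon with the target's substitution, and the ketal at C4' leaves a single electrophilic site. The regiochemistry of ring C is therefore a property of 5, not of the reaction. The forward reaction must achieve 1,2-addition to a carbonyl group flanked by a methyl group and a peri hydrogen without touching the acidic C1 methyl group, hence magnesium and not lithium. Each precursor is a bicyclic compound two steps from a commercial material, and the naphthalene half is never needed as a halide or an organometallic.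

**5 to 3.** The two C4'–O bonds are cut. Ketal 5 comes from oxidative dearomatisation of naphthol 3, through the para-methoxylated naphthol 4, by oxidising the free para position of a 1-naphthol twice in an alcohol solvent. The hydroxyl group of 3 marks the future axis carbon and its para position the future methoxy carbon.

**3 to 1.** The C2'–CH3 bond is cut and ring C is taken back to the saturated ring of tetralone 1. The only enolisable position of 1 is C2', so a one-carbon electrophile enters there (exocyclic enone 2), and shifting the exocyclic double bond into the ring gives the naphthol. The carbonyl carbon of 1 is C1' and its methoxy group is the C5' methoxy group, so the whole naphthalene pattern derives from one commercial ketone.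

**9 to 8.** The C5–I bond is cut. Electrophilic iodination of isoquinoline 8 is expected at C5 (reasons at step 4). Iodine is preferred to bromine because exchange with an alkyl-magnesium reagent is then fast at low temperature.

**8 to 6.** Ring A is cut at C1–N2, N2–C3 and C1–C8a. Isoquinoline 8 is the nitrogen analogue of 2-benzopyrylium salt 7, which arises from arylacetone 6 by ring acetylation and cyclodehydration. A nitrogen source then exchanges the ring oxygen for nitrogen by ring opening and ring closure. Both methoxy groups and the C3 methyl group are already in 6; the acetyl donor supplies C1 with its methyl group.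

## Alternatives that were turned down

Alternative 1: The textbook disconnection cuts C5–C1' between two finished arenes. The forward key step is a Suzuki–Miyaura coupling of 9 with boronic acid A1, made from bromide A2 by bromine–lithium exchange and borylation. It was turned down for three reasons.
- Both partners are di-ortho-substituted and electron-rich. Oxidative addition into 9 is slow, transmetalation of A1 competes with protodeboronation at the para-methoxy-activated C1', and reductive elimination must press four ortho groups together at palladium.
- A2 is not commercial. Its arene must first be built in several steps and then brominated, where C1' (ortho to methyl, para to the C4' methoxy group) competes with C8' (para to the C5' methoxy group).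
- The route would be roughly twice as long as the chosen one and would still end in its least reliable step.

Alternative 2: A biomimetic cut of the same bond by phenol oxidation. One-electron oxidation of a mixture of naphthol A3 and isoquinolinol A4 (an iron or copper oxidant, or anodic oxidation in a fluorinated alcohol) would couple C1' (para to the C4' hydroxyl) with C5 (para to the C8 hydroxyl) to give biaryl A5, followed by double O-methylation to 12. It was turned down because nothing in the structures enforces cross-coupling over homo-coupling.
- A3 is the more easily oxidised partner; its radical dimerises at C1' and the dimer is oxidised further.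
- A4 is protonated on nitrogen in the acidic media these couplings need and is then a poor nucleophile.
- A4 offers C7 as well as C5, and A3 offers C3' (ortho) as well as C1'.
- A5 is more electron-rich than either partner and would be oxidised in preference to them.
- The final methylation must spare the nitrogen, and A3 and A4 each need a selectively mono-O-methylated pattern, so the route is not shorter.

Alternative 3: Construction of ring C on the isoquinoline from a furan. Negishi coupling of 9 with a 3-methyl-2-furylzinc reagent would give furan A6. A [4+2] cycloaddition of A6 with an aryne carrying the future C5' methoxy group would give the oxygen-bridged adduct A7, and acid would open the bridge to a naphthol that is methylated to 12. The attraction is that the coupling that makes A6 is far less hindered. It was turned down because two selectivities are left to chance.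
- The unsymmetrical aryne must orient so that its methoxy group ends up peri to the bridgehead C–H and not to the aryl-bearing bridgehead.
- The productive bridge opening ionises the C1'–O bond, but the cation at C4' is the better one (ortho-methoxybenzylic, allylic with the methyl-bearing terminus), while the cation at C1' sits next to a protonated isoquinoline. Ionisation at C4' leads to a 1,2-aryl shift and a non-aromatic ketone.
- It needs four steps from 9 where the chosen route needs two.

Key step: step 5

## Route

Step 1
Reactants: 1 5-methoxy-3,4-dihydronaphthalen-1(2H)-one (5-methoxy-1-tetralone)
Product: 3 5-methoxy-2-methylnaphthalen-1-ol, via exocyclic enone 2 (not isolated)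
Conditions: (CH2O)n, PhNHMe·CF3CO2H, THF, reflux; aqueous wash; then RhCl3·3H2O (5 mol %), EtOH, reflux
Reagents that add atoms: paraformaldehyde (as formaldehyde) C=O
Why: Mannich-type alpha-methylenation at C2', the only enolisable position, gives exocyclic enone 2; RhCl3-catalysed migration of the exocyclic double bond into the ring gives the keto tautomer of 3, so the isomerisation is driven by aromatisation and places the methyl group on C2' without a regiochemical choice.

Step 2
Reactants: 3 5-methoxy-2-methylnaphthalen-1-ol
Product: 5 4,4,5-trimethoxy-2-methylnaphthalen-1(4H)-one, via para-methoxynaphthol 4 (not isolated)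
Conditions: PhI(OAc)2 (2.2 equiv), MeOH, 0 °C to rt
Reagents that add atoms: methanol CO
Why: Oxidative dearomatisation of a phenol by trivalent iodine: the first equivalent delivers methanol to the free para position C4' (preferred over the methyl-bearing ortho carbon) and tautomerisation gives 4; the second equivalent oxidises 4 to the para-quinone monoketal 5, which leaves C1' as the only carbonyl carbon and masks C4'.

Step 3
Reactants: 6 1-(3,5-dimethoxyphenyl)propan-2-one
Product: 8 6,8-dimethoxy-1,3-dimethylisoquinoline, via benzopyrylium tetrafluoroborate 7 (not isolated)
Conditions: Ac2O, HBF4·OEt2, 0 °C to rt; then conc. aq. NH3, EtOH, rt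
Reagents that add atoms: acetic anhydride CC(=O)OC(C)=O; ammonia N
Why: Friedel–Crafts acetylation ortho to the acetonyl chain (para to one methoxy group, ortho to the other) and cyclodehydration of the resulting 1,5-dicarbonyl unit give the aromatic 2-benzopyrylium salt 7; ammonia opens the pyrylium ring at C1 and recloses it on nitrogen (pyrylium-to-pyridine exchange), which should give 8 with both methyl groups in place.

Step 4
Reactants: 8 6,8-dimethoxy-1,3-dimethylisoquinoline
Product: 9 5-iodo-6,8-dimethoxy-1,3-dimethylisoquinoline
Conditions: NIS (1.05 equiv), CF3CO2H, MeCN, 0 °C to rt, dark
Reagents that add atoms: N-iodosuccinimide O=C1CCC(=O)N1I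
Why: Electrophilic aromatic iodination; in acid ring A is protonated and inert, and of the two open positions of ring B the alpha-type C5 (para to the C8 methoxy group, ortho to the C6 methoxy group) should be attacked in preference to C7, which lies between two methoxy groups and whose Wheland intermediate places charge on C8a next to the protonated C1=N unit.

Step 5
Reactants: 9 5-iodo-6,8-dimethoxy-1,3-dimethylisoquinoline; 5 4,4,5-trimethoxy-2-methylnaphthalen-1(4H)-one
Product: 11 1-(6,8-dimethoxy-1,3-dimethylisoquinolin-5-yl)-4,4,5-trimethoxy-2-methyl-1,4-dihydronaphthalen-1-ol (racemic), via arylmagnesium chloride 10 (not isolated)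
Conditions: 9, iPrMgCl·LiCl (1.1 equiv), THF, −15 to 0 °C; then LaCl3·2LiCl (30 mol %) and 5, THF, 0 °C to rt; H2O quench
Reagents that add atoms: none
Why: Iodine–magnesium exchange on 9 is fast because the aryl anion is sp2-bound and held by the ortho methoxy group, and the magnesium reagent is too weakly basic to deprotonate the C1 methyl group or add to C1=N, so 10 should form cleanly. 10 then adds in the 1,2-sense to C1', the only carbonyl carbon of 5, activated by the oxophilic lanthanum salt, which also suppresses electron transfer and conjugate addition. The closest known reaction type is the 1,2-addition of aryl-magnesium and aryl-lithium reagents to para-quinone monoketals to give para-quinol ketals; the addition of 2,6-disubstituted aryl metals to anthraquinone on the way to 9,10-diarylanthracenes shows that carbinols this crowded can be made this way. No ring is closed: the step forms the C5–C1' bond, the future biaryl axis, by attack perpendicular to the plane of ring C, so the C2' methyl group and the peri C8'–H lie beside the trajectory and no reductive elimination between two hindered aryl groups on a metal is needed. The new stereocentre C1' forms as a racemate and needs no control because step 6 makes it trigonal. The site selectivity the step needs, attack at C1' and not C4', is secured by the substrate, in which C4' is a ketal and no longer electrophilic; this also fixes the remaining oxygen para to the new bond. Attack at the beta carbon C3' is disfavoured by the adjacent quaternary ketal carbon. The ketal, the aryl ethers and the isoquinoline ring are inert to the aryl-magnesium reagent at or below room temperature.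

Step 6
Reactants: 11 1-(6,8-dimethoxy-1,3-dimethylisoquinolin-5-yl)-4,4,5-trimethoxy-2-methyl-1,4-dihydronaphthalen-1-ol
Product: 12 5-(4,5-dimethoxy-2-methylnaphthalen-1-yl)-6,8-dimethoxy-1,3-dimethylisoquinoline (racemic about the C5–C1' axis)
Conditions: Zn dust (10 equiv), glacial AcOH, THF, rt to 50 °C; basic work-up
Reagents that add atoms: none
Why: Reductive aromatisation of a para-quinol ketal: in acetic acid the ketal ionises to a methoxy-stabilised, benzylic and allylic oxocarbenium ion, zinc transfers two electrons, and the resulting allyl-zinc species expels the C1' hydroxyl group as water in a vinylogous elimination, so ring C becomes aromatic with one methoxy group left on C4'. The same low-valent-metal and acid reaction type converts para-quinols into phenols and hindered 9,10-diaryl-9,10-dihydroanthracene-9,10-diols into 9,10-diarylanthracenes; aryl ethers and the protonated isoquinoline should survive, the C1' stereocentre disappears and the axis forms as the racemate.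

## Compound list

1 | 5-methoxy-3,4-dihydronaphthalen-1(2H)-one (5-methoxy-1-tetralone) | O=C1CCCc2c(OC)cccc12 | starting material
2 | 5-methoxy-2-methylidene-3,4-dihydronaphthalen-1(2H)-one | C=C1CCc2c(OC)cccc2C1=O | intermediate
3 | 5-methoxy-2-methylnaphthalen-1-ol | Cc1ccc2c(OC)cccc2c1O | intermediate
4 | 4,5-dimethoxy-2-methylnaphthalen-1-ol | Cc1cc(OC)c2c(OC)cccc2c1O | intermediate
5 | 4,4,5-trimethoxy-2-methylnaphthalen-1(4H)-one | CC1=CC(OC)(OC)c2c(OC)cccc2C1=O | intermediate
6 | 1-(3,5-dimethoxyphenyl)propan-2-one | CC(=O)Cc1cc(OC)cc(OC)c1 | starting material
7 | 6,8-dimethoxy-1,3-dimethylisochromenylium (2-benzopyrylium) tetrafluoroborate | COc1cc(OC)c2c(C)[o+]c(C)cc2c1.F[B-](F)(F)F | intermediate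
8 | 6,8-dimethoxy-1,3-dimethylisoquinoline | COc1cc(OC)c2c(C)nc(C)cc2c1 | intermediate
9 | 5-iodo-6,8-dimethoxy-1,3-dimethylisoquinoline | COc1cc(OC)c2c(C)nc(C)cc2c1I | intermediate
10 | (6,8-dimethoxy-1,3-dimethylisoquinolin-5-yl)magnesium chloride (as its LiCl complex) | COc1cc(OC)c2c(C)nc(C)cc2c1[Mg]Cl | intermediate
11 | 1-(6,8-dimethoxy-1,3-dimethylisoquinolin-5-yl)-4,4,5-trimethoxy-2-methyl-1,4-dihydronaphthalen-1-ol (racemic) | COc1cc(OC)c2c(C)nc(C)cc2c1C1(O)C(C)=CC(OC)(OC)c2c(OC)cccc21 | intermediate
12 | 5-(4,5-dimethoxy-2-methylnaphthalen-1-yl)-6,8-dimethoxy-1,3-dimethylisoquinoline (racemic about the C5–C1' axis) | COc1cc(OC)c2c(C)nc(C)cc2c1-c1c(C)cc(OC)c2c(OC)cccc12 | target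

## Step count and risk

Total step count: 6. Longest linear sequence: 4 steps (1 to 3 to 5 to 11 to 12, or 6 to 8 to 9 to 11 to 12).

**Step 5 (key step).** The most likely failure is that the congested 1,2-addition is outrun by single-electron transfer from the aryl-magnesium species to the cross-conjugated dienone, which would reduce the dienone and protonate the aryl metal. Conjugate addition at C3' or incomplete exchange, letting the isopropyl reagent add instead, are the other risks. A full equivalent of the lanthanum salt is the first adjustment. The fallback joins the halves at the aromatic level by a Negishi coupling; it sets out from 5 and 9 and comes back at 12. Ketal 5 is reduced with Na2S2O4 in aqueous THF to naphthol 4, which Tf2O and pyridine convert into 4,5-dimethoxy-2-methylnaphthalen-1-yl trifluoromethanesulfonate F1. Iodide 9 is converted as in step 5 into 10 and transmetalated with ZnCl2 to (6,8-dimethoxy-1,3-dimethylisoquinolin-5-yl)zinc chloride F2. Coupling F1 with F2 using Pd2(dba)3 and a bulky dialkylbiarylphosphine in THF/NMP at 70 °C, a known way to tetra-ortho-substituted biaryls, should give 12 directly.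

**Step 6.** Acid-induced ionisation may run ahead of electron transfer. A 1,2-shift of the aryl group (dienone–phenol type) or hydrolysis of the ketal with loss of the C4' methyl ether could then occur before reduction. The fallback separates the events with known reactions; it sets out from 11 and comes back at 12. Mild aqueous acid (oxalic acid on wet silica) hydrolyses the ketal to the para-quinol 4-(6,8-dimethoxy-1,3-dimethylisoquinolin-5-yl)-4-hydroxy-8-methoxy-3-methylnaphthalen-1(4H)-one F3. Na2S2O4 or Zn/AcOH reduces it to 4-(6,8-dimethoxy-1,3-dimethylisoquinolin-5-yl)-8-methoxy-3-methylnaphthalen-1-ol F4. The naphthoxide is then O-methylated with a slight excess of MeI and K2CO3 in acetone, where the hindered nitrogen between two methyl groups should not compete, to give 12.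

**Step 2.** The second oxidation must place a second methoxy group on C4' next to the peri C5' methoxy group. Crowding may slow it, so that attack at the ortho carbon C2' or hydrolysis to the quinone by adventitious water takes over. The fallback uses the quinone on purpose; it sets out from 3 and comes back at 12. Naphthol 3 is oxidised with (KSO3)2NO in buffered aqueous acetone to 5-methoxy-2-methylnaphthalene-1,4-dione F5. Reagent 10 should add to its C1' carbonyl group, the more electrophilic one, because the C4' carbonyl group is deactivated by the peri methoxy group through ring D and by the C2' methyl group through the enone. This gives quinol F3, which is carried through F4 to 12 as described for step 6. This path relies on an innate preference where the main route has a masked carbonyl group, which is why it is the fallback.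

**Step 4.** Iodination may be slow on the protonated heterocycle, or may go partly to C7 or to a di-iodide. The fallback installs the halogen before ring A exists; it sets out from 6 and comes back at 9. NBS in MeCN brominates 6 at the position ortho to the side chain and para to a methoxy group to give 1-(2-bromo-3,5-dimethoxyphenyl)propan-2-one F6. The conditions of step 3 (the only remaining position ortho to the side chain is acetylated) convert F6 into 5-bromo-6,8-dimethoxy-1,3-dimethylisoquinoline F7. A copper-catalysed aromatic Finkelstein exchange (CuI, NaI, trans-N,N'-dimethylcyclohexane-1,2-diamine, dioxane, 110 °C) gives 9.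

## Further compounds

F1 | step 5 | 4,5-dimethoxy-2-methylnaphthalen-1-yl trifluoromethanesulfonate | Cc1cc(OC)c2c(OC)cccc2c1OS(=O)(=O)C(F)(F)F
F2 | step 5 | (6,8-dimethoxy-1,3-dimethylisoquinolin-5-yl)zinc chloride | COc1cc(OC)c2c(C)nc(C)cc2c1[Zn]Cl
F3 | step 6 | 4-(6,8-dimethoxy-1,3-dimethylisoquinolin-5-yl)-4-hydroxy-8-methoxy-3-methylnaphthalen-1(4H)-one (racemic) | COc1cc(OC)c2c(C)nc(C)cc2c1C1(O)C(C)=CC(=O)c2c(OC)cccc21
F4 | step 6 | 4-(6,8-dimethoxy-1,3-dimethylisoquinolin-5-yl)-8-methoxy-3-methylnaphthalen-1-ol | COc1cc(OC)c2c(C)nc(C)cc2c1-c1c(C)cc(O)c2c(OC)cccc12
F5 | step 2 | 5-methoxy-2-methylnaphthalene-1,4-dione | CC1=CC(=O)c2c(OC)cccc2C1=O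
F6 | step 4 | 1-(2-bromo-3,5-dimethoxyphenyl)propan-2-one | CC(=O)Cc1cc(OC)cc(OC)c1Br
F7 | step 4 | 5-bromo-6,8-dimethoxy-1,3-dimethylisoquinoline | COc1cc(OC)c2c(C)nc(C)cc2c1Br
A1 | alternative 1 | (4,5-dimethoxy-2-methylnaphthalen-1-yl)boronic acid | Cc1cc(OC)c2c(OC)cccc2c1B(O)O
A2 | alternative 1 | 1-bromo-4,5-dimethoxy-2-methylnaphthalene | Cc1cc(OC)c2c(OC)cccc2c1Br
A3 | alternative 2 | 8-methoxy-3-methylnaphthalen-1-ol | Cc1cc(O)c2c(OC)cccc2c1
A4 | alternative 2 | 6-methoxy-1,3-dimethylisoquinolin-8-ol | COc1cc(O)c2c(C)nc(C)cc2c1
A5 | alternative 2 | 5-(4-hydroxy-5-methoxy-2-methylnaphthalen-1-yl)-6-methoxy-1,3-dimethylisoquinolin-8-ol | COc1cc(O)c2c(C)nc(C)cc2c1-c1c(C)cc(O)c2c(OC)cccc12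
A6 | alternative 3 | 6,8-dimethoxy-1,3-dimethyl-5-(3-methylfuran-2-yl)isoquinoline | COc1cc(OC)c2c(C)nc(C)cc2c1-c1occc1C
A7 | alternative 3 | 1-(6,8-dimethoxy-1,3-dimethylisoquinolin-5-yl)-5-methoxy-2-methyl-1,4-dihydro-1,4-epoxynaphthalene (racemic) | COc1cccc2c1C1OC2(C(C)=C1)c1c(OC)cc(OC)c2c(C)nc(C)cc12
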